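Follow the fraction of each substrate left, not the product made. You will run Monday's, Thursday's and Friday's flasks, which differ in temperature and share a single-handed free catalyst.

| setting | autumn | summer | dusk | Monday's | Thursday's | Friday's |
|---|---|---|---|---|---|---|
| left-handed substrate | 16 mM | 16 mM | 8 mM | 16 mM | 16 mM | 16 mM |
| right-handed substrate | 16 mM | 16 mM | 8 mM | 16 mM | 16 mM | 16 mM |
| reagent | 32 mM | 72 mM | 48 mM | 48.0 mM | 48.0 mM | 48.0 mM |
| free catalyst | 0.21 mM (in portions, 3) | 0.21 mM (in portions, 3) | 0.21 mM (in portions, 3) | 0.21 mM (in portions, 3) | 0.21 mM (in portions, 3) | 0.21 mM (in portions, 3) |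
| temperature | 20 °C | 40 °C | 20 °C | 40 °C | 25 °C | 55 °C |
| remark | run made earlier; portions every 2.0 h | run made earlier; portions every 2.0 h | run made earlier; portions every 2.0 h | the portions of free catalyst follow each other after 2.0 h, the first at the start | the portions of free catalyst follow each other after 2.0 h, the first at the start | the portions of free catalyst follow each other after 2.0 h, the first at the start |
| time |  |  |  | 10 h | 10 h | 10 h |

| run | time / h | left-handed product / % | right-handed product / % |
|---|---|---|---|
| autumn | 1.00 | 1.6 | 0 |
| autumn | 4.00 | 3.0 | 0.5 |
| autumn | 5.00 | 2.8 | 0.6 |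
| autumn | 8.00 | 8.4 | 0.3 |
| autumn | 15.0 | 20.1 | 0.7 |
| summer | 0.417 | 0.9 | 0.2 |
| summer | 1.33 | 3.2 | 0 |
| summer | 2.00 | 4.1 | 1.8 |
| summer | 3.00 | 6.2 | 2.6 |
| summer | 5.00 | 12.9 | 4.7 |
| summer | 6.00 | 17.8 | 4.4 |
| dusk | 1.33 | 3.5 | 0.4 |
| dusk | 4.00 | 6.9 | 2.8 |
| dusk | 8.00 | 22.9 | 3.9 |
| dusk | 10.0 | 25.8 | 2.5 |
| dusk | 15.0 | 34.4 | 7.0 |

(scatter of a reading: 1 percentage point)

- free catalyst is single-handed; left-handed substrate and right-handed substrate are mirror images of each other, charged as a racemate, each of them at the stated concentration
- the numbers in the tables scatter with a standard deviation of 1 percentage point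
- an excess is the difference of the two amounts in percent of their sum
- an excess is below zero if the other one leads

1. the flask with the highest excess of left-handed product over right-handed product ("all alike" if they lie within 1.5 percentage points) (Monday's / Thursday's / Friday's / all alike)
2. excess of left-handed product over right-handed product at the end, Monday's
3. excess of left-handed product over right-handed product at the end, Thursday's
4. excess of left-handed product over right-handed product at the end, Friday's

One thing looks wrong. The autumn and dusk runs share 20 °C and a catalyst charge, yet at 15.0 h autumn reads an excess of 93.3% and dusk 66.2%. Reckon with fractions left. Each substrate is half of the charge, so its fraction left is one minus two times its product reading. Divide the logarithm of the left-handed fraction by that of the right-handed fraction: this is the selectivity factor, s. The last dusk reading gives s = 7.72. By its last reading the autumn run holds 59.8% of its left-handed substrate, and there this s reckons 3.22% of right-handed product. The autumn reading of 0.7% is lower by 2.5 percentage points, with a scatter of 1 point. That reading is smaller than its scatter. With the reckoned amount, the autumn excess comes to 72.4%.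

My own reckoning starts from the summer run, at Monday's 40 °C. Its last two readings give on average s = 3.90, the ratio of the logarithms of the fractions left at 40 °C. I assume it holds at any c(reagent). Scaling the last summer reading by time and c(reagent), I estimate 19.8% of left-handed product for Monday's. That leaves 60.4% of left-handed substrate and 87.9% of right-handed substrate, so the excess is 53.1%. For Thursday's, I borrow dusk's s, read at 20 °C, although that flask runs at 25 °C. At the same fraction left it reckons 72.5%. Friday's is hotter. On my assumption, the lower s at 40 °C than at 20 °C is a temperature effect, so I place Friday's below Monday's.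

The forecast names Thursday's, with 58% for Monday's, 68% for Thursday's and 42% for Friday's: “The coolest flask should be the most selective.” On Monday's it stands above my 53.1%, and on Thursday's below my 72.5%.

The flasks give 51.4% for Monday's, 69.5% for Thursday's and 30.8% for Friday's, so Thursday's leads.

    reagent ⇌ dormant form (K = 0.250, k = 0.00180 /min, Ea = 96.0 kJ/mol, ΔH = 21.0 kJ/mol)
    free catalyst + left-handed substrate ⇌ catalyst intermediate A (K = 120 /M, k = 326 /M/min, Ea = 49.0 kJ/mol, ΔH = −53.0 kJ/mol)
    free catalyst + right-handed substrate ⇌ catalyst intermediate B (K = 84.0 /M, k = 155 /M/min, Ea = 37.0 kJ/mol, ΔH = −23.0 kJ/mol)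
    reagent + catalyst intermediate A → free catalyst + left-handed product (k = 4.12 /M/min, Ea = 41.0 kJ/mol)
    reagent + catalyst intermediate B → free catalyst + right-handed product (k = 0.845 /M/min, Ea = 43.0 kJ/mol)
    (constants at 25 °C)

In Monday's, 59% of the left-handed substrate is left at 10.0 h. With s = 3.90, that reckons 87.3% of the right-handed substrate, and the flask holds 86%. Now take Monday's flask with 0.36 mM of free catalyst. It has 41% of its left-handed substrate left, and the same s reckons 79.6% of right-handed substrate, where the flask holds 78%. Its excess reckons to 48.5% and stands at 47.1%.

(The data were computed with constants of no real substance; noise was put on by code.)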